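**Retrosynthetic overview**

- The target comes in one fluoride step from its ring A C2 O-TBS ether, 2-(trimethylsilyl)ethyl ester; the (R)-acetate and the Z olefin are already in place.
- Ring A is disconnected to a 2-pyranone and a ketene acetal. Ring A atoms C6 (chain), C1 (CO2H), C2 (OH), C3 (H) are the diene carbons C6, C5, C4, C3 of a 6-alkyl-4-silyloxy-2-oxo-2H-pyran-5-carboxylate, and C4 (OH), C5 (H) are the two carbons of 1,1-bis(trimethylsilyloxy)ethene. The new bonds are C5–C6 and C3–C4; CO2 and Me3SiOH are lost.
- The pyranone comes from a beta-keto ester and malonyl dichloride, so the substitution pattern of ring A is fixed before the arene exists.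
- The beta-keto ester comes from a C16 acetoxy acid via its acyl Meldrum's acid and 2-(trimethylsilyl)ethanol. The acid comes from (R)-oct-1-yn-3-ol and 8-bromooctanoic acid by acetylide alkylation, Lindlar reduction and acetylation; the stereocentre is bought.
- Ring order: the pyranone ring is made first (step 6) and is then converted into carbocyclic ring A (step 9).

Key step: step 9

Assumption: lithium, imidazolium or tetrabutylammonium salts of a numbered compound that exist only until work-up are treated as that compound, and the hydroxypyranone is drawn as its 4-hydroxy-2-oxo tautomer.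

**Route**

Step 1
Reactants: 1 (R)-oct-1-yn-3-ol; 2 8-bromooctanoic acid
Product: 3 (R)-11-hydroxyhexadec-9-ynoic acid
Conditions: 2, n-BuLi (1.0 equiv), THF, −78 °C; 1, n-BuLi (2.1 equiv), THF/DMPU, −78 to −20 °C; combine, −20 °C to rt; 1 M HCl
Reagents that add atoms: none
Why: SN2 alkylation of a lithium acetylide, in which the C-lithiated carbon of doubly deprotonated 1 is far more nucleophilic than its alkoxide or the carboxylate of 2 and attacks the primary bromide, leaving the (R) carbinol centre untouched.

Step 2
Reactants: 3 (R)-11-hydroxyhexadec-9-ynoic acid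
Product: 4 (9Z,11R)-11-hydroxyhexadec-9-enoic acid
Conditions: H2 (1 atm), Pd/CaCO3 poisoned with Pb(OAc)2, quinoline, EtOAc, rt, monitored to one equivalent of uptake
Reagents that add atoms: none
Why: Lindlar semihydrogenation delivers H2 syn on the poisoned palladium surface to give the Z olefin, quinoline suppresses over-reduction and isomerisation, and the carbinol centre is not involved.

Step 3
Reactants: 4 (9Z,11R)-11-hydroxyhexadec-9-enoic acid
Product: 6 (9Z,11R)-11-acetoxyhexadec-9-enoic acid, via mixed acetic anhydride 5 (not isolated)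
Conditions: Ac2O (2.5 equiv), pyridine, DMAP (cat.), CH2Cl2, 0 °C to rt; then H2O/THF, rt
Reagents that add atoms: acetic anhydride, CC(=O)OC(C)=O; water, O (hydrolysis of 5, supplies at most one carboxyl oxygen)
Why: DMAP-catalysed acylation of the secondary allylic alcohol proceeds with retention because the C–O bond is not broken, and the carboxyl group, transiently converted into mixed anhydride 5, is returned by water.

Step 4
Reactants: 6 (9Z,11R)-11-acetoxyhexadec-9-enoic acid; 7 Meldrum's acid (2,2-dimethyl-1,3-dioxane-4,6-dione)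
Product: 8 5-[(9Z,11R)-11-acetoxy-1-hydroxyhexadec-9-en-1-ylidene]-2,2-dimethyl-1,3-dioxane-4,6-dione
Conditions: DCC (1.1 equiv), DMAP (1.5 equiv), CH2Cl2, 0 °C to rt; filter; cold aq. KHSO4 wash
Reagents that add atoms: none
Why: Oikawa–Yonemitsu C-acylation, in which the carbodiimide-activated acid acylates the highly acidic C5 of Meldrum's acid under DMAP catalysis, conditions that leave the allylic acetate alone.

Step 5
Reactants: 8 acyl Meldrum's acid; 9 2-(trimethylsilyl)ethanol
Product: 11 2-(trimethylsilyl)ethyl (11Z,13R)-13-acetoxy-3-oxooctadec-11-enoate, via acylketene 10 (not isolated)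
Conditions: 9 (2 equiv), toluene, 90 °C
Reagents that add atoms: none
Why: Thermal fragmentation of the acyl Meldrum's acid releases acetone and CO2, and acylketene 10 is trapped by the alcohol (Oikawa–Yonemitsu beta-keto ester synthesis) under neutral conditions that the acetate and the Z olefin tolerate.

Step 6
Reactants: 11 beta-keto ester; 12 malonyl dichloride
Product: 13 2-(trimethylsilyl)ethyl 6-[(8Z,10R)-10-acetoxypentadec-8-en-1-yl]-4-hydroxy-2-oxo-2H-pyran-5-carboxylate
Conditions: 12 (1.2 equiv), CH2Cl2, 0 to 40 °C, slow N2 sweep to carry off HCl; evaporate, crystallise or rapid chromatography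
Reagents that add atoms: none
Why: Condensation of malonyl dichloride with a beta-keto ester (C-acylation at C2 and O-acylation of the ketone enol, in either order) closes the 4-hydroxy-2-pyranone with the ketone carbon as C6 and the ester-bearing carbon as C5, so the regiochemistry is unambiguous, and sweeping out HCl is meant to spare the allylic acetate and the silylethyl ester.

Step 7
Reactants: 13 hydroxypyranone
Product: 14 2-(trimethylsilyl)ethyl 6-[(8Z,10R)-10-acetoxypentadec-8-en-1-yl]-4-(tert-butyldimethylsilyloxy)-2-oxo-2H-pyran-5-carboxylate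
Conditions: TBSCl (1.2 equiv), imidazole (1.5 equiv), CH2Cl2, 0 °C to rt; dilute with pentane, filter under argon, concentrate; used without aqueous work-up
Reagents that add atoms: tert-butyldimethylsilyl chloride, CC(C)(C)[Si](C)(C)Cl
Why: O-silylation of a vinylogous carboxylic acid, in which the acidic 4-OH reacts readily and the 2-pyranone form is expected to be kept because silyl groups equilibrate to the more stable lactone tautomer; the product is a moisture-sensitive vinylogous silyl ester and is therefore kept away from water.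

Step 8
Reactants: 15 trimethylsilyl acetate
Product: 16 1,1-bis(trimethylsilyloxy)ethene
Conditions: LiN(i-Pr)2 (1.05 equiv, commercial solution), THF, −78 °C; Me3SiCl (1.1 equiv), −78 °C to rt; pentane, filter, distil under reduced pressure
Reagents that add atoms: chlorotrimethylsilane, C[Si](C)(C)Cl
Why: Kinetic enolisation of the silyl ester followed by O-silylation with the hard chlorosilane is the standard preparation of bis-silyl ketene acetals.

Step 9
Reactants: 14 silyloxypyranone; 16 1,1-bis(trimethylsilyloxy)ethene
Product: 20 2-(trimethylsilyl)ethyl 6-[(8Z,10R)-10-acetoxypentadec-8-en-1-yl]-2-(tert-butyldimethylsilyloxy)-4-hydroxybenzoate, via bridged lactone 17 (not isolated), via cyclohexadiene ketal 18 (not isolated), via aryl trimethylsilyl ether 19 (not isolated)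
Conditions: 16 (4 equiv), toluene, sealed tube, 110–130 °C, argon; then THF/0.5 M aq. citric acid, 0 °C
Reagents that add atoms: none
Why: The electron-rich alkene of 16 should add across C3 and C6 of the electron-poor diene of 14 in an inverse-electron-demand Diels–Alder reaction that is probably strongly asynchronous (the CH2–C6 bond leading), bridged lactone 17 should then expel CO2 by retro-(4+2) cleavage, diene 18 should lose Me3SiOH across its bis-silyl ketal carbon and the vinylogously acidic CH2, and the labile ArO–SiMe3 bond of 19 is hydrolysed in the work-up while the hindered TBS ether ortho to the ester remains. The closest known reaction type is the benzannulation of 2-pyranone-5-carboxylates (coumalates) with ketene acetals to 4-alkoxybenzoates; the 4-silyloxy donor and the 6-alkyl group of 14 and the bis-silyl acetal go beyond the close examples, which is why heating and an excess of 16 are planned. Ring A is closed by an intermolecular (4+2) annulation that makes both new ring bonds (C5–C6 and C3–C4, ring A numbering) in one operation, the six-membered carbocycle taking the place of the six-membered lactone. No new stereocentre persists, since the two bridgehead centres of 17 are erased on aromatisation, and the remote acetate-bearing centre is untouched under these neutral conditions. The selectivity needed is regiochemical and is secured by matched polarity: the nucleophilic CH2 of 16 bonds to pyranone C6 (beta to the C5 ester, delta to the lactone carbonyl) and the acetal carbon to pyranone C3 (the beta-carbon of the C4 silyl enol ether), which puts the new oxygen para to the ester.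

Step 10
Reactants: 20 protected ring A ester
Product: 21 6-[(8Z,10R)-10-acetoxypentadec-8-en-1-yl]-2,4-dihydroxybenzoic acid (target)
Conditions: TBAF (4 equiv), AcOH (2 equiv), THF, 0 °C to rt; cold pH 4 buffer, extraction and concentration below 25 °C
Reagents that add atoms: none
Why: Fluoride-induced desilylation frees the C2 phenol and triggers beta-elimination of the 2-silylethyl ester (ethene and Me3SiF) without attack at the hindered carbonyl, the acetic acid buffer keeps the medium too weakly basic to cleave or transfer the secondary acetate, and the cold, mildly acidic work-up avoids decarboxylation of the resorcylic acid.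

**Compound list**

1 | (R)-oct-1-yn-3-ol | CCCCC[C@H](C#C)O | starting material
2 | 8-bromooctanoic acid | OC(=O)CCCCCCCBr | starting material
3 | (R)-11-hydroxyhexadec-9-ynoic acid | CCCCC[C@H](C#CCCCCCCCC(=O)O)O | intermediate
4 | (9Z,11R)-11-hydroxyhexadec-9-enoic acid | CCCCC[C@H](/C=C\CCCCCCCC(=O)O)O | intermediate
5 | acetic (9Z,11R)-11-acetoxyhexadec-9-enoic anhydride | CCCCC[C@H](/C=C\CCCCCCCC(=O)OC(C)=O)OC(C)=O | intermediate (not isolated)
6 | (9Z,11R)-11-acetoxyhexadec-9-enoic acid | CCCCC[C@H](/C=C\CCCCCCCC(=O)O)OC(C)=O | intermediate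
7 | Meldrum's acid (2,2-dimethyl-1,3-dioxane-4,6-dione) | CC1(C)OC(=O)CC(=O)O1 | starting material
8 | 5-[(9Z,11R)-11-acetoxy-1-hydroxyhexadec-9-en-1-ylidene]-2,2-dimethyl-1,3-dioxane-4,6-dione | CCCCC[C@H](/C=C\CCCCCCCC(O)=C1C(=O)OC(C)(C)OC1=O)OC(C)=O | intermediate
9 | 2-(trimethylsilyl)ethanol | C[Si](C)(C)CCO | starting material
10 | (9Z,11R)-11-acetoxyhexadec-9-enoylketene | CCCCC[C@H](/C=C\CCCCCCCC(=O)C=C=O)OC(C)=O | intermediate (not isolated)
11 | 2-(trimethylsilyl)ethyl (11Z,13R)-13-acetoxy-3-oxooctadec-11-enoate | CCCCC[C@H](/C=C\CCCCCCCC(=O)CC(=O)OCC[Si](C)(C)C)OC(C)=O | intermediate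
12 | malonyl dichloride | O=C(Cl)CC(=O)Cl | starting material
13 | 2-(trimethylsilyl)ethyl 6-[(8Z,10R)-10-acetoxypentadec-8-en-1-yl]-4-hydroxy-2-oxo-2H-pyran-5-carboxylate | CCCCC[C@H](/C=C\CCCCCCCC1=C(C(=O)OCC[Si](C)(C)C)C(O)=CC(=O)O1)OC(C)=O | intermediate
14 | 2-(trimethylsilyl)ethyl 6-[(8Z,10R)-10-acetoxypentadec-8-en-1-yl]-4-(tert-butyldimethylsilyloxy)-2-oxo-2H-pyran-5-carboxylate | CCCCC[C@H](/C=C\CCCCCCCC1=C(C(=O)OCC[Si](C)(C)C)C(O[Si](C)(C)C(C)(C)C)=CC(=O)O1)OC(C)=O | intermediate
15 | trimethylsilyl acetate | CC(=O)O[Si](C)(C)C | starting material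
16 | 1,1-bis(trimethylsilyloxy)ethene | C=C(O[Si](C)(C)C)O[Si](C)(C)C | intermediate
17 | 2-(trimethylsilyl)ethyl 1-[(8Z,10R)-10-acetoxypentadec-8-en-1-yl]-5-(tert-butyldimethylsilyloxy)-3-oxo-8,8-bis(trimethylsilyloxy)-2-oxabicyclo[2.2.2]oct-5-ene-6-carboxylate (bridgehead configurations not defined) | CCCCC[C@H](/C=C\CCCCCCCC12OC(=O)C(C(O[Si](C)(C)C(C)(C)C)=C1C(=O)OCC[Si](C)(C)C)C(O[Si](C)(C)C)(O[Si](C)(C)C)C2)OC(C)=O | intermediate (not isolated)
18 | 2-(trimethylsilyl)ethyl 2-[(8Z,10R)-10-acetoxypentadec-8-en-1-yl]-6-(tert-butyldimethylsilyloxy)-4,4-bis(trimethylsilyloxy)cyclohexa-1,5-diene-1-carboxylate | CCCCC[C@H](/C=C\CCCCCCCC1=C(C(=O)OCC[Si](C)(C)C)C(O[Si](C)(C)C(C)(C)C)=CC(O[Si](C)(C)C)(O[Si](C)(C)C)C1)OC(C)=O | intermediate (not isolated)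
19 | 2-(trimethylsilyl)ethyl 6-[(8Z,10R)-10-acetoxypentadec-8-en-1-yl]-2-(tert-butyldimethylsilyloxy)-4-(trimethylsilyloxy)benzoate | CCCCC[C@H](/C=C\CCCCCCCc1cc(O[Si](C)(C)C)cc(O[Si](C)(C)C(C)(C)C)c1C(=O)OCC[Si](C)(C)C)OC(C)=O | intermediate (not isolated)
20 | 2-(trimethylsilyl)ethyl 6-[(8Z,10R)-10-acetoxypentadec-8-en-1-yl]-2-(tert-butyldimethylsilyloxy)-4-hydroxybenzoate | CCCCC[C@H](/C=C\CCCCCCCc1cc(O)cc(O[Si](C)(C)C(C)(C)C)c1C(=O)OCC[Si](C)(C)C)OC(C)=O | intermediate
21 | 6-[(8Z,10R)-10-acetoxypentadec-8-en-1-yl]-2,4-dihydroxybenzoic acid | CCCCC[C@H](/C=C\CCCCCCCc1cc(O)cc(O)c1C(=O)O)OC(C)=O | target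

**Step count**

Total step count: 10.
Longest linear sequence: 9 (steps 1–7, 9 and 10; step 8 is a one-step side branch).

**Steps most likely to fail**

1. Step 9 (key step). The cycloaddition may not start, because the 4-silyloxy donor raises the pyranone LUMO and C6 is fully substituted. The first C–C bond may also be followed by silyl transfer instead of ring closure, or the ketene acetal may be used up by O-to-C silyl migration or protodesilylation before it reacts.
Fallback, from 6 to 21, building ring A by ketene trapping and aldol aromatisation of a diketo-dioxinone. 2,2,6-Trimethyl-4H-1,3-dioxin-4-one is acetylated through its lithium dienolate (LiN(SiMe3)2, then acetyl chloride, THF, −78 °C) to 2,2-dimethyl-6-(2-oxopropyl)-4H-1,3-dioxin-4-one F1. Acid 6 is converted with carbonyldiimidazole into its imidazolide F2. The dianion of F1 (LiN(i-Pr)2, THF, −78 °C, used in excess) is acylated at its terminal carbon by F2 to give the diketo-dioxinone F3; the acyl imidazole is far more electrophilic than the secondary acetate at this temperature. Heating F3 with 9 in toluene should release acetone and an acylketene that is trapped as the triketo ester F4. Et3N followed by AcOH should then bring about aldol condensation and dehydration to 2-(trimethylsilyl)ethyl 6-[(8Z,10R)-10-acetoxypentadec-8-en-1-yl]-2,4-dihydroxybenzoate F5. Buffered TBAF as in step 10 then removes the silylethyl ester and gives 21.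

2. Step 6. During the slow condensation the HCl formed may ionise or transpose the Z-allylic acetate or cleave the silylethyl ester, malonyl dichloride may self-condense, or ring closure may stop at an open acylation product.
Fallback, from 6 to 13, by acylation of a 3-oxoglutarate, which generates no free HCl at the ring-forming stage. Acid 6 is converted with oxalyl chloride and catalytic DMF (CH2Cl2, 0 °C) into (9Z,11R)-11-acetoxyhexadec-9-enoyl chloride F6. Dimethyl 3-oxopentanedioate is transesterified with 9 (toluene, reflux, removal of methanol) to bis[2-(trimethylsilyl)ethyl] 3-oxopentanedioate F7. MgCl2 and pyridine in CH2Cl2 should C-acylate F7 with F6 to give bis[2-(trimethylsilyl)ethyl] 2-[(9Z,11R)-11-acetoxyhexadec-9-enoyl]-3-oxopentanedioate F8. Heating F8 in xylene should expel 9 from the unsubstituted beta-keto ester arm, and the acylketene so formed is captured by the enol of the new acyl group to close the lactone, giving 13.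

3. Step 1. The alkylation of the doubly lithiated alkynol by the sparingly soluble lithium bromo-carboxylate may be slow, with competing dehydrobromination or O-alkylation, so that conversion is low and the chiral alkynol is wasted.
Fallback, from 2 to 3, making the carbinol centre by asymmetric reduction instead of buying it. Lithium acetylide–ethylenediamine complex in DMSO displaces the bromide of 2 to give dec-9-ynoic acid F9, which is esterified (MeOH, cat. H2SO4) to methyl dec-9-ynoate F10. Acyl Sonogashira coupling with hexanoyl chloride (PdCl2(PPh3)2, CuI, Et3N) should give methyl 11-oxohexadec-9-ynoate F11. Noyori transfer hydrogenation with RuCl[(R,R)-TsDPEN](p-cymene) in i-PrOH, the catalyst enantiomer expected from the established sense for ynones to give the (R) carbinol, should furnish methyl (R)-11-hydroxyhexadec-9-ynoate F12. LiOH in THF/H2O then gives 3.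

**Further compounds**

F1 | step 9 | 2,2-dimethyl-6-(2-oxopropyl)-4H-1,3-dioxin-4-one | CC(=O)CC1=CC(=O)OC(C)(C)O1
F2 | step 9 | 1-[(9Z,11R)-11-acetoxyhexadec-9-enoyl]imidazole | CCCCC[C@H](/C=C\CCCCCCCC(=O)n1ccnc1)OC(C)=O
F3 | step 9 | 6-[(11Z,13R)-13-acetoxy-2,4-dioxooctadec-11-en-1-yl]-2,2-dimethyl-4H-1,3-dioxin-4-one | CCCCC[C@H](/C=C\CCCCCCCC(=O)CC(=O)CC1=CC(=O)OC(C)(C)O1)OC(C)=O
F4 | step 9 | 2-(trimethylsilyl)ethyl (15Z,17R)-17-acetoxy-3,5,7-trioxodocos-15-enoate | CCCCC[C@H](/C=C\CCCCCCCC(=O)CC(=O)CC(=O)CC(=O)OCC[Si](C)(C)C)OC(C)=O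
F5 | step 9 | 2-(trimethylsilyl)ethyl 6-[(8Z,10R)-10-acetoxypentadec-8-en-1-yl]-2,4-dihydroxybenzoate | CCCCC[C@H](/C=C\CCCCCCCc1cc(O)cc(O)c1C(=O)OCC[Si](C)(C)C)OC(C)=O
F6 | step 6 | (9Z,11R)-11-acetoxyhexadec-9-enoyl chloride | CCCCC[C@H](/C=C\CCCCCCCC(Cl)=O)OC(C)=O
F7 | step 6 | bis[2-(trimethylsilyl)ethyl] 3-oxopentanedioate | C[Si](C)(C)CCOC(=O)CC(=O)CC(=O)OCC[Si](C)(C)C
F8 | step 6 | bis[2-(trimethylsilyl)ethyl] 2-[(9Z,11R)-11-acetoxyhexadec-9-enoyl]-3-oxopentanedioate | CCCCC[C@H](/C=C\CCCCCCCC(=O)C(C(=O)OCC[Si](C)(C)C)C(=O)CC(=O)OCC[Si](C)(C)C)OC(C)=O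
F9 | step 1 | dec-9-ynoic acid | C#CCCCCCCCC(=O)O
F10 | step 1 | methyl dec-9-ynoate | C#CCCCCCCCC(=O)OC
F11 | step 1 | methyl 11-oxohexadec-9-ynoate | CCCCCC(=O)C#CCCCCCCCC(=O)OC
F12 | step 1 | methyl (R)-11-hydroxyhexadec-9-ynoate | CCCCC[C@H](C#CCCCCCCCC(=O)OC)O
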